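The readings were generated by integration for an exercise.

Start with a subtraction: take the impurity from the precatalyst charge, assuming that each impurity removes one catalyst, and divide by the charge. The share that remains, 42.9% for teal, is the working share.

the same everywhere: substrate 27 mM; gas 11 mM (held); precatalyst 14 µM

| charge | impurity | remark | time |
|---|---|---|---|
| south | 1.4 µM | run made earlier |  |
| south-west | 4.9 µM | run made earlier |  |
| red | 2.0 µM |  | 12 d |
| amber | 4.0 µM |  | 12 d |
| teal | 8.0 µM |  | 12 d |

| south: time / d | south: target / % | south-west: time / d | south-west: target / % |
|---|---|---|---|
| 2.50 | 97 | 1.04 | 51 |
| 5.00 | 99 | 1.67 | 70 |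
| 8.00 | 101 | 3.00 | 96 |
| 10.0 | 100 | 6.00 | 98 |
| 12.0 | 99 | 12.0 | 102 |

(scatter of a reading: 2 percentage points)

- at the start none of the gas is in solution
- "hardly changes" means that all values lie within two and a half points (for a concentration: within two and a half percent of the largest)

- [target] at the end for red, amber, teal, in this order
- the shape of the row from first to last (falls, then rises / rises all the way / falls all the way / hardly changes / rises, then falls)

Read the pace from the south-west run, whose working share is 65.0%: its reading of 51% target at 1.04 d gives, treating the loss of substrate as pseudo-first-order with the gas held, a constant of 0.686 /d. Take this reading as cautious, for the south-west reading of 96% at 3.00 d stands above the 87.2% it predicts.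

Scale the constant by the working share, and this reckoning of mine puts teal at 0.452 /d, a substrate half-life of 1.53 d, much shorter than the 12 d you have. So expect teal, when you come, to hold 0.440% of its substrate and 26.9 mM target. Red and amber carry less impurity than teal, so on this reckoning they run faster, and the row hardly changes. Keep the gas held at 11 mM, the level at which the pace was read, and let no further impurity in, since on this reckoning it lowers the working share.

The forecast, reasoning “If each impurity removes one catalyst”, gives 27 mM, 27 mM and 27 mM, a row whose shape is: hardly changes.

The flask gives 27.0 mM, 27.0 mM and 27.0 mM for red, amber and teal, and the shape is: hardly changes.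

substrate + free catalyst → catalyst intermediate A (k = 6010 /M/h); gas ⇌ partner, rate k2*(csat - [partner]) (kL = 1.66 /h); catalyst intermediate B → free catalyst + target (k = 2280 /h); precatalyst → free catalyst (k = 0.685 /h); free catalyst + impurity → spent catalyst (k = 7.53 × 10⁵ /M/h); partner + catalyst intermediate A → catalyst intermediate B (k = 13200 /M/h) Teal at 12.0 d holds 0.0110% of its substrate as such. Set the working share of teal, 42.9%, beside its free catalyst at that time, 42.9% of the catalyst charged, with 57.1% as spent catalyst. Then make the same subtraction for amber, which gives 71.4%, and amber at 12.0 d holds free catalyst at 71.4% of the catalyst charged.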